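**Retrosynthetic overview**

- Numbering: ring A (cyclopentane) is C1(Me)–C2–C3–C4(iPr)–C5(OH); ring B (cycloheptane) is C5–C6–C7–C8(Me,OH)–C9(OAr)–C10–C1. The target is (1R,4R,5S,8R,9R): 1-Me, 4-iPr and 5-OH are mutually cis (cis ring fusion), 9-OAr is cis and 8-OH trans to 5-OH.
- Feature: C9–C10–C1(Me)–C2–C3–C4 plus the three isopropyl carbons is the intact carbon chain of (S)-citronellol; its methyl-bearing CH becomes the quaternary C1 and is the only source of absolute configuration.
- Late stage: 9-O-anisoate ⇒ 5,8,9-triol ⇒ 8,9-epoxide cis to 5-OH (water opens C8 with inversion) ⇒ C8=C9 alkene ⇒ ring-closing metathesis (ring B, formed second) of a diene whose arms come from 3-methylbut-3-enyl Grignard addition to a C5 ketone and methylenation of a C9 aldehyde.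
- Early stage: the C4 configuration of that ketone ⇒ hydroxyl-directed epoxidation, epoxide-to-allylic-alcohol isomerisation and hydroxyl-directed hydrogenation of a C4=C5 cyclopentene ⇒ ring A (formed first) by insertion of an alkylidene carbene at C5 into the tertiary C1–H bond of an isopropyl ketone ⇒ silylated (S)-citronellol.

Key step: step 4

Assumption: (S)-(−)-citronellol is used in high enantiomeric purity, because no later step can correct the configuration at C1.

**Route**

Step 1
Reactants: 1 (S)-(−)-citronellol, (3S)-3,7-dimethyloct-6-en-1-ol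
Product: 2 tert-butyl{[(3S)-3,7-dimethyloct-6-en-1-yl]oxy}dimethylsilane
Conditions: TBSCl, imidazole, DMF, 0 °C → rt
Reagents that add atoms: tert-butyldimethylsilyl chloride, CC(C)(C)[Si](C)(C)Cl
Why: Imidazole-promoted silylation of a primary alcohol gives a silyl ether that should withstand borane, basic peroxide and organolithium reagents, and no stereocentre is touched.

Step 2
Reactants: 2 tert-butyl{[(3S)-3,7-dimethyloct-6-en-1-yl]oxy}dimethylsilane
Product: 4 (6S)-8-(tert-butyldimethylsilyloxy)-2,6-dimethyloctan-3-ol (both C3 epimers), via dialkylborane 3 (not isolated)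
Conditions: BH3·THF (0.6 equiv), THF, 0 °C → rt; then NaOH aq, H2O2, 0 °C → rt
Reagents that add atoms: hydrogen peroxide, OO (oxygen of the new hydroxyl); borane, B (boron only in intermediate 3)
Why: Hydroboration–oxidation places boron and then hydroxyl on the less substituted carbon of the trisubstituted alkene, next to the isopropyl group; the new carbinol centre forms as both epimers, which is of no consequence because it is oxidised in step 3.

Step 3
Reactants: 4 (6S)-8-(tert-butyldimethylsilyloxy)-2,6-dimethyloctan-3-ol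
Product: 5 (6S)-8-(tert-butyldimethylsilyloxy)-2,6-dimethyloctan-3-one
Conditions: Dess–Martin periodinane, NaHCO3, CH2Cl2, 0 °C → rt
Reagents that add atoms: none
Why: Buffered Dess–Martin oxidation of a secondary alcohol should give the isopropyl ketone without affecting the silyl ether or the remote stereocentre.

Step 4
Reactants: 5 (6S)-8-(tert-butyldimethylsilyloxy)-2,6-dimethyloctan-3-one; 6 (trimethylsilyl)diazomethane
Product: 9 tert-butyldimethyl{2-[(1R)-1-methyl-3-(propan-2-yl)cyclopent-2-en-1-yl]ethoxy}silane, via diazoalkene 7 (not isolated), via alkylidene carbene 8 (not isolated)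
Conditions: Me3SiCHN2 (1.5 equiv), n-BuLi, THF, −78 °C; then 5, −78 °C → rt
Reagents that add atoms: none
Why: Lithiated 6 adds to the ketone, the β-silyl alkoxide collapses by Peterson-type loss of Me3SiOLi to diazoalkene 7, and loss of N2 gives alkylidene carbene 8, whose carbene carbon becomes C5. The closest known reaction type is the cyclopentene annulation of ketones through alkylidene carbenes generated with lithiated trimethylsilyldiazomethane. Ring A closes by a 1,5 C–H insertion: C5 bonds to C1 while the C4=C5 double bond formed in the olefination stays in the ring. The quaternary C1 is set by the citronellol stereocentre, because the insertion is concerted and proceeds with retention at the C–H carbon. The step needs site selectivity, and the substrate secures it: the tertiary C1–H is the only C–H bond that can close a five-membered ring (the isopropyl side reaches only a four-membered ring, the rest of the chain only six or more), and tertiary C–H bonds are the most reactive toward such carbenes. The 1,2-alkyl shift to an alkyne is slow for a dialkyl carbene, the silyl ether oxygen is too remote to intercept it, and excess reagent at low temperature compensates for any enolisation of the ketone.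

Step 5
Reactants: 9 tert-butyldimethyl{2-[(1R)-1-methyl-3-(propan-2-yl)cyclopent-2-en-1-yl]ethoxy}silane
Product: 10 2-[(1R)-1-methyl-3-(propan-2-yl)cyclopent-2-en-1-yl]ethan-1-ol
Conditions: Bu4NF, THF, rt
Reagents that add atoms: none
Why: Fluoride-mediated desilylation frees the primary hydroxyl that serves as the directing group in step 6.

Step 6
Reactants: 10 2-[(1R)-1-methyl-3-(propan-2-yl)cyclopent-2-en-1-yl]ethan-1-ol
Product: 11 2-[(1S,2R,5S)-2-methyl-5-(propan-2-yl)-6-oxabicyclo[3.1.0]hexan-2-yl]ethan-1-ol (oxirane oxygen cis to the hydroxyethyl arm)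
Conditions: VO(acac)2 (5 mol%), t-BuOOH (in decane), CH2Cl2, 0 °C → rt
Reagents that add atoms: tert-butyl hydroperoxide, CC(C)(C)OO
Why: In this hydroxyl-directed epoxidation the vanadium alkoxide of the bishomoallylic alcohol delivers the peroxide oxygen intramolecularly, so the oxirane should form on the ring face that carries the hydroxyethyl arm, a face that the methyl and the CH2CH2O arm on C1 would not differentiate well without direction.

Step 7
Reactants: 11 2-[(1S,2R,5S)-2-methyl-5-(propan-2-yl)-6-oxabicyclo[3.1.0]hexan-2-yl]ethan-1-ol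
Product: 12 (1S,5R)-5-(2-hydroxyethyl)-5-methyl-2-(propan-2-yl)cyclopent-2-en-1-ol (ring hydroxyl cis to the hydroxyethyl arm)
Conditions: LiNEt2 (from Et2NH and n-BuLi, 4 equiv), Et2O, 0 °C → reflux
Reagents that add atoms: none
Why: In this lithium-amide epoxide-to-allylic-alcohol isomerisation (syn β-elimination) the base removes the ring C3 hydrogen cis to the oxirane oxygen and the C4–O bond breaks, so the C5–O bond keeps its configuration, the side-chain alkoxide cannot open the oxirane because it sits on the same face, and any isopropylidene isomer from removal of the isopropyl methine would converge to the same diol in step 8.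

Step 8
Reactants: 12 (1S,5R)-5-(2-hydroxyethyl)-5-methyl-2-(propan-2-yl)cyclopent-2-en-1-ol
Product: 13 (1R,2R,5R)-2-(2-hydroxyethyl)-2-methyl-5-(propan-2-yl)cyclopentan-1-ol
Conditions: [Ir(cod)(PCy3)(py)]PF6 (5 mol%), H2 (1 atm), CH2Cl2, rt
Reagents that add atoms: none
Why: In this hydroxyl-directed hydrogenation both hydroxyls lie on the same ring face and bind the cationic iridium complex, so hydrogen is delivered to C4 from that face and the isopropyl group is placed on the face of the C1 methyl group, which sets C4.

Step 9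
Reactants: 13 (1R,2R,5R)-2-(2-hydroxyethyl)-2-methyl-5-(propan-2-yl)cyclopentan-1-ol
Product: 14 2-[(1R,3R)-1-methyl-2-oxo-3-(propan-2-yl)cyclopentyl]acetaldehyde
Conditions: (COCl)2, DMSO, CH2Cl2, −78 °C; then Et3N, −78 → 0 °C
Reagents that add atoms: none
Why: In the Swern oxidation both hydroxyls are converted into alkoxysulfonium salts before base is added, so no hydroxy aldehyde is present to close to a lactol and be over-oxidised to the lactone, and the hindered tertiary C4–H should not epimerise at or below 0 °C.

Step 10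
Reactants: 14 2-[(1R,3R)-1-methyl-2-oxo-3-(propan-2-yl)cyclopentyl]acetaldehyde
Product: 15 (2R,5R)-2-methyl-5-(propan-2-yl)-2-(prop-2-en-1-yl)cyclopentan-1-one
Conditions: Ph3PCH3Br, KN(SiMe3)2, THF, −78 → 0 °C
Reagents that add atoms: methyltriphenylphosphonium bromide, C[P+](c1ccccc1)(c1ccccc1)c1ccccc1.[Br-]
Why: Wittig methylenation should be chemoselective for the aldehyde, because the ketone is flanked by a quaternary and a tertiary carbon, and the fast low-temperature reaction limits enolisation toward C4.

Step 11
Reactants: 15 (2R,5R)-2-methyl-5-(propan-2-yl)-2-(prop-2-en-1-yl)cyclopentan-1-one; 16 4-bromo-2-methylbut-1-ene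
Product: 18 (1S,2R,5R)-2-methyl-1-(3-methylbut-3-en-1-yl)-5-(propan-2-yl)-2-(prop-2-en-1-yl)cyclopentan-1-ol, via 3-methylbut-3-enylmagnesium bromide 17 (not isolated)
Conditions: 16, Mg, THF, 35 °C; then 15, LaCl3·2LiCl (1 equiv), THF, 0 °C
Reagents that add atoms: magnesium, [Mg] (only in intermediate 17)
Why: Grignard 1,2-addition with LaCl3·2LiCl, which activates the congested carbonyl and suppresses enolisation, should occur from the face opposite the C4 isopropyl group (the face of C4–H and the allyl arm), so the new chain ends cis to the allyl arm and the C5 hydroxyl cis to isopropyl and methyl.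

Step 12
Reactants: 18 (1S,2R,5R)-2-methyl-1-(3-methylbut-3-en-1-yl)-5-(propan-2-yl)-2-(prop-2-en-1-yl)cyclopentan-1-ol
Product: 19 (3R,3aS,8aR)-6,8a-dimethyl-3-(propan-2-yl)-2,3,4,5,8,8a-hexahydroazulen-3a(1H)-ol (cis-fused; C8=C9 alkene in the numbering of the overview)
Conditions: (H2IMes)(PCy3)Cl2Ru=CHPh (second-generation Grubbs catalyst, 5 mol%), CH2Cl2 (5 mM), 40 °C
Reagents that add atoms: none
Why: Ring-closing metathesis joins the monosubstituted allyl alkene and the 1,1-disubstituted alkene, which are cis on ring A, so the cis-fused trisubstituted cycloheptene of ring B should close with loss of ethene, and the free tertiary alcohol is tolerated.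

Step 13
Reactants: 19 (3R,3aS,8aR)-6,8a-dimethyl-3-(propan-2-yl)-2,3,4,5,8,8a-hexahydroazulen-3a(1H)-ol
Product: 20 (3R,3aS,6S,7R,8aR)-6,7-epoxy-6,8a-dimethyl-3-(propan-2-yl)octahydroazulen-3a(1H)-ol (8,9-epoxide, oxirane oxygen cis to the 5-hydroxyl)
Conditions: VO(acac)2 (5 mol%), t-BuOOH (in decane), CH2Cl2, 0 °C → rt
Reagents that add atoms: tert-butyl hydroperoxide, CC(C)(C)OO
Why: In this transannular hydroxyl-directed epoxidation the C5 hydroxyl, bishomoallylic to both alkene carbons, delivers oxygen to its own face of ring B, which sets C8 and C9 and also prevents the hydroxyl from later opening the oxirane from the rear.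

Step 14
Reactants: 20 (3R,3aS,6S,7R,8aR)-6,7-epoxy-6,8a-dimethyl-3-(propan-2-yl)octahydroazulen-3a(1H)-ol
Product: 21 (3R,3aS,6R,7R,8aR)-6,8a-dimethyl-3-(propan-2-yl)decahydroazulene-3a,6,7-triol (5,8,9-triol in the numbering of the overview)
Conditions: HClO4 (cat.), THF/H2O, 0 °C
Reagents that add atoms: water, O
Why: In acid-catalysed epoxide hydrolysis water attacks the tertiary C8 with inversion, so the 8-hydroxyl ends trans to the retained 9-oxygen and trans to the 5-hydroxyl, and cold dilute acid should leave the tertiary C5 alcohol intact.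

Step 15
Reactants: 21 (3R,3aS,6R,7R,8aR)-6,8a-dimethyl-3-(propan-2-yl)decahydroazulene-3a,6,7-triol; 22 4-methoxybenzoyl chloride
Product: 23 (1R,3aR,5R,6R,8aS)-6,8a-dihydroxy-3a,6-dimethyl-1-(propan-2-yl)decahydroazulen-5-yl 4-methoxybenzoate (target)
Conditions: 22, pyridine, DMAP (cat.), CH2Cl2, 0 °C → rt
Reagents that add atoms: none
Why: DMAP-catalysed acylation should esterify only the secondary 9-hydroxyl, because the two tertiary hydroxyls are unreactive under these conditions, and no stereocentre is touched.

**Compound list**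

1 | (S)-(−)-citronellol, (3S)-3,7-dimethyloct-6-en-1-ol | CC(C)=CCC[C@H](C)CCO | starting material
2 | tert-butyl{[(3S)-3,7-dimethyloct-6-en-1-yl]oxy}dimethylsilane | CC(C)=CCC[C@H](C)CCO[Si](C)(C)C(C)(C)C | intermediate
3 | bis[(6S)-8-(tert-butyldimethylsilyloxy)-2,6-dimethyloctan-3-yl]borane (epimers at the boron-bearing carbons) | CC(C)C(CC[C@H](C)CCO[Si](C)(C)C(C)(C)C)BC(CC[C@H](C)CCO[Si](C)(C)C(C)(C)C)C(C)C | intermediate (not isolated)
4 | (6S)-8-(tert-butyldimethylsilyloxy)-2,6-dimethyloctan-3-ol (both C3 epimers) | CC(C)C(O)CC[C@H](C)CCO[Si](C)(C)C(C)(C)C | intermediate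
5 | (6S)-8-(tert-butyldimethylsilyloxy)-2,6-dimethyloctan-3-one | CC(C)C(=O)CC[C@H](C)CCO[Si](C)(C)C(C)(C)C | intermediate
6 | (trimethylsilyl)diazomethane | C[Si](C)(C)C=[N+]=[N-] | starting material
7 | tert-butyl{[(3S)-6-(diazomethylidene)-3,7-dimethyloctyl]oxy}dimethylsilane (diazoalkene) | CC(C)C(=C=[N+]=[N-])CC[C@H](C)CCO[Si](C)(C)C(C)(C)C | intermediate (not isolated)
8 | (5S)-7-(tert-butyldimethylsilyloxy)-5-methyl-2-(propan-2-yl)hept-1-en-1-ylidene (alkylidene carbene) | CC(C)C(=[C])CC[C@H](C)CCO[Si](C)(C)C(C)(C)C | intermediate (not isolated)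
9 | tert-butyldimethyl{2-[(1R)-1-methyl-3-(propan-2-yl)cyclopent-2-en-1-yl]ethoxy}silane | CC(C)C1=C[C@@](C)(CCO[Si](C)(C)C(C)(C)C)CC1 | intermediate
10 | 2-[(1R)-1-methyl-3-(propan-2-yl)cyclopent-2-en-1-yl]ethan-1-ol | CC(C)C1=C[C@@](C)(CCO)CC1 | intermediate
11 | 2-[(1S,2R,5S)-2-methyl-5-(propan-2-yl)-6-oxabicyclo[3.1.0]hexan-2-yl]ethan-1-ol | CC(C)[C@@]12CC[C@](C)(CCO)[C@@H]1O2 | intermediate
12 | (1S,5R)-5-(2-hydroxyethyl)-5-methyl-2-(propan-2-yl)cyclopent-2-en-1-ol | CC(C)C1=CC[C@](C)(CCO)[C@@H]1O | intermediate
13 | (1R,2R,5R)-2-(2-hydroxyethyl)-2-methyl-5-(propan-2-yl)cyclopentan-1-ol | CC(C)[C@H]1CC[C@](C)(CCO)[C@@H]1O | intermediate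
14 | 2-[(1R,3R)-1-methyl-2-oxo-3-(propan-2-yl)cyclopentyl]acetaldehyde | CC(C)[C@H]1CC[C@](C)(CC=O)C1=O | intermediate
15 | (2R,5R)-2-methyl-5-(propan-2-yl)-2-(prop-2-en-1-yl)cyclopentan-1-one | CC(C)[C@H]1CC[C@](C)(CC=C)C1=O | intermediate
16 | 4-bromo-2-methylbut-1-ene | C=C(C)CCBr | starting material
17 | (3-methylbut-3-en-1-yl)magnesium bromide | C=C(C)CC[Mg]Br | intermediate (not isolated)
18 | (1S,2R,5R)-2-methyl-1-(3-methylbut-3-en-1-yl)-5-(propan-2-yl)-2-(prop-2-en-1-yl)cyclopentan-1-ol | CC(C)[C@H]1CC[C@](C)(CC=C)[C@]1(O)CCC(C)=C | intermediate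
19 | (3R,3aS,8aR)-6,8a-dimethyl-3-(propan-2-yl)-2,3,4,5,8,8a-hexahydroazulen-3a(1H)-ol | CC1=CC[C@@]2(C)CC[C@H](C(C)C)[C@@]2(O)CC1 | intermediate
20 | (3R,3aS,6S,7R,8aR)-6,7-epoxy-6,8a-dimethyl-3-(propan-2-yl)octahydroazulen-3a(1H)-ol | O1[C@@H]2C[C@@]3(C)CC[C@H](C(C)C)[C@@]3(O)CC[C@]12C | intermediate
21 | (3R,3aS,6R,7R,8aR)-6,8a-dimethyl-3-(propan-2-yl)decahydroazulene-3a,6,7-triol | O[C@@H]1C[C@@]2(C)CC[C@H](C(C)C)[C@@]2(O)CC[C@@]1(C)O | intermediate
22 | 4-methoxybenzoyl chloride | COc1ccc(C(=O)Cl)cc1 | starting material
23 | (1R,3aR,5R,6R,8aS)-6,8a-dihydroxy-3a,6-dimethyl-1-(propan-2-yl)decahydroazulen-5-yl 4-methoxybenzoate | COc1ccc(C(=O)O[C@@H]2C[C@@]3(C)CC[C@H](C(C)C)[C@@]3(O)CC[C@@]2(C)O)cc1 | target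

**Step count**

Total: 15 steps. Longest linear sequence: 15 steps, from 1 to 23; the Grignard reagent 17 is made and used within step 11.

**Steps most likely to fail, with fallbacks**

Step 4 (key step). The lithiated diazomethane may act as a base and enolise the ketone instead of adding to it, so that ketone is returned and conversion stalls. The fallback sets out from 5. A Wittig reaction with (bromomethylene)triphenylphosphorane (from (bromomethyl)triphenylphosphonium bromide and KOtBu, THF, −78 °C → rt) should give the vinyl bromide tert-butyl{[(3S)-6-(bromomethylidene)-3,7-dimethyloctyl]oxy}dimethylsilane F1 as an E/Z mixture. α-Elimination with KN(SiMe3)2 in Et2O at rt would then generate the alkylidene carbenoid from either isomer, and the same 1,5 insertion into the C1–H bond with retention brings the route back at 9.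

Step 7. The amide base may remove the oxirane C5–H instead of the ring C3–H, leading through a lithiated epoxide to carbonyl products, or the syn-elimination may be sluggish in the cyclopentene oxide. The fallback sets out from 10 and bypasses steps 6 to 8. Silylation with 1,1,3,3-tetramethyldisilazane (neat, 60 °C) should give dimethyl{2-[(1R)-1-methyl-3-(propan-2-yl)cyclopent-2-en-1-yl]ethoxy}silane F2. Intramolecular hydrosilylation (Pt2[(CH2=CHSiMe2)2O]3 cat., toluene, 60 °C) is forced by the tether onto the alkene face of the side chain, silicon bonding to C5 and hydrogen to C4, to give the cyclic siloxane (1R,6R,9R)-2,2,6-trimethyl-9-(propan-2-yl)-3-oxa-2-silabicyclo[4.3.0]nonane F3. Tamao–Fleming oxidation (H2O2, KF, KHCO3, THF/MeOH, rt) replaces the C–Si bond by C–OH with retention and frees the primary alcohol, which rejoins the route at 13.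

Step 11. The Grignard reagent may enolise or reduce the congested ketone instead of adding, or add with too little preference for the face opposite the isopropyl group. The fallback sets out from 15 and forms the side chain in two smaller bond constructions. Corey–Chaykovsky methylenation with dimethylsulfonium methylide (Me3SI, KN(SiMe3)2, THF, −10 °C), a small nucleophile that should also attack opposite the isopropyl group, would give the spiro-epoxide (3S,4R,7R)-4-methyl-7-(propan-2-yl)-4-(prop-2-en-1-yl)-1-oxaspiro[2.4]heptane F4, with the oxirane oxygen cis to isopropyl and methyl. Opening at the oxirane CH2 with 2-methylallylmagnesium chloride and catalytic CuI (THF, −30 °C) forms the C6–C7 bond and returns to the route at 18.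

**Further compounds**

F1 | step 4 | tert-butyl{[(3S)-6-(bromomethylidene)-3,7-dimethyloctyl]oxy}dimethylsilane (E/Z mixture) | CC(C)C(=CBr)CC[C@H](C)CCO[Si](C)(C)C(C)(C)C
F2 | step 7 | dimethyl{2-[(1R)-1-methyl-3-(propan-2-yl)cyclopent-2-en-1-yl]ethoxy}silane | CC(C)C1=C[C@@](C)(CCO[SiH](C)C)CC1
F3 | step 7 | (1R,6R,9R)-2,2,6-trimethyl-9-(propan-2-yl)-3-oxa-2-silabicyclo[4.3.0]nonane | CC(C)[C@H]1CC[C@]2(C)CCO[Si](C)(C)[C@H]12
F4 | step 11 | (3S,4R,7R)-4-methyl-7-(propan-2-yl)-4-(prop-2-en-1-yl)-1-oxaspiro[2.4]heptane | CC(C)[C@H]1CC[C@](C)(CC=C)[C@]12CO2
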